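The data come from a simulation for an exercise; noise was put on by code.

Slowness is the first reading of a curve that goes flat, and I test it before I believe it.

in all of them: free catalyst 10 mol%
- delta: substrate 0.0050 M; partner 1.1 equiv; run made earlier
- beta: substrate 0.0075 M; partner 1.1 equiv; run made earlier
- gamma: substrate 0.010 M; partner 1.7 equiv; run made earlier
- flask: substrate 0.010 M; partner 1.10 equiv; time 2.0 d

- delta (time / h: substrate / %, target / %): 8.00: 81.1, 13.3; 15.0: 79.0, 15.0; 25.0: 77.6, 16.7; 30.0: 78.8, 16.6; 40.0: 78.1, 16.4; 50.0: 78.1, 15.2
- beta (time / h: substrate / %, target / %): 4.00: 81.0, 12.6; 6.00: 79.7, 14.9; 10.0: 78.5, 15.7; 20.0: 77.7, 15.3; 30.0: 78.2, 15.6; 50.0: 78.0, 15.6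
- gamma (time / h: substrate / %, target / %): 4.00: 73.4, 18.5; 8.00: 71.5, 19.0; 15.0: 71.8, 19.6; 25.0: 71.8, 18.9; 50.0: 71.5, 19.1

(readings scatter by 0.5 percentage points)

- the reaction counts as stopped when no species that holds the substrate changes by six tenths of a point or more over the second half of the time

1. why nothing more happens at 2.0 d, or that something still does (all of the substrate has reacted / it is still moving / the partner has run out first / no working catalyst is left / forward and back rates have come level)
2. conversion of substrate at 2.0 d
3. amount of target at 2.0 d, in percent of the substrate charged

I build the flask one process at a time, with x the fraction of the substrate charge that has reacted and e the equivalents of partner. With the main step running forward and nothing else, substrate is the limiting reagent and x runs to one, the whole charge. The delta and beta runs refuse this: they go flat with substrate near 78.0%, though partner remains.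

So I add the way back, taking a step with two species on each side, target and an unseen companion each counted as x. The forward rate goes as (one minus x) times (e minus x), and the back rate as x times x. Dividing one by the other at the level point removes time, and concentration with it, leaving the position quotient: x times x over (one minus x) times (e minus x). The last readings give 0.0697 for delta, 0.0705 for beta and 0.0803 for gamma, and I carry their mean, 0.0735, as a reading with their scatter. Solved for this flask's partner charge, it cuts x from the whole charge to 22.4%. The gamma run, at this flask's concentration, is flat from 8.00 h, and this flask has 2.0 d.

The rest is what the target readings lack. In beta, target is a share 0.709 of the reacted substrate, and something unseen holds the remainder. Conversion stays, but my target falls to 15.9%.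

The forecast says forward and back rates have come level, with conversion 22% and target 15.6%: “This points to an equilibrium with no net change in mole number.” Its conversion lies under mine, and so does its target.

The flask gives forward and back rates have come level, with conversion 22.6% and target 15.4%.

    2 catalyst intermediate C → spent catalyst (k = 12.0 M⁻¹ min⁻¹)
    target + free catalyst ⇌ isomer of the product + free catalyst, rate k2*[free catalyst]*[target] forward; the back reaction follows from the equilibrium constant (K = 0.320, k = 190 M⁻¹ min⁻¹)
    partner + free catalyst ⇌ catalyst intermediate A (K = 13.0 M⁻¹, k = 80.0 M⁻¹ min⁻¹)
    catalyst intermediate D ⇌ free catalyst + target (K = 0.0300 M, k = 1.00 min⁻¹)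
    substrate + catalyst intermediate A ⇌ catalyst intermediate B (K = 54.0 M⁻¹, k = 69.0 M⁻¹ min⁻¹)
    catalyst intermediate B ⇌ released group + catalyst intermediate C (K = 0.00260 M, k = 0.760 min⁻¹)
    catalyst intermediate C ⇌ catalyst intermediate D (K = 0.930, k = 1.10 min⁻¹)

In this flask, substrate's half-life by the forward rate of its binding to catalyst intermediate A alone is 0.071 d at 0.0372 d, shorter than the 2.0 d allowed. Yet 77% of the substrate is left at 2.00 d, and the flask's own numbers give a quotient of 0.0751 against my 0.0735. A run can part from the forecast at partner 0.675 equiv or 1.67 equiv, with the other amounts and the time held, or at substrate 0.00171 M, with the equivalents, loadings and time held: at each of these, conversion has moved 5 points.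

For the neighbour flask with 4.40 equiv of partner, 0.0735 gives x of 41.4% and, with the share 0.709, target 29.4%. Computed, it reaches conversion 41.6% and target 28.9%.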